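Readings and results were generated by integration from invented constants; the scatter is artificial.

At the last autumn reading single product stands far above bis adduct, 59.5% against 4.0%. So for eta, zeta and theta, one recipe stopped at three times, two numbers are wanted: how much the second addition of coupling partner takes back, and how fast the first addition runs.

| setting | spring | noon | autumn | eta | zeta | theta |
|---|---|---|---|---|---|---|
| starting material | 0.52 M | 1.2 M | 0.78 M | 0.78 M | 0.78 M | 0.78 M |
| coupling partner | 1.17 M | 1.17 M | 2.3 M | 1.17 M | 1.17 M | 1.17 M |
| remark | run made earlier | run made earlier | run made earlier |  |  |  |
| time |  |  |  | 5.0 min | 50 min | 15 min |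

| run | time / min | over-reaction product / % | starting material / % | bis adduct / % | single product / % |
|---|---|---|---|---|---|
| spring | 0.333 | 0 | 95.7 | 0.9 | 5.0 |
| spring | 1.00 | 0 | 86.3 | 0 | 13.4 |
| spring | 2.00 | 0 | 75.7 | 0.4 | 24.1 |
| spring | 3.00 | 0.4 | 66.3 | 0.6 | 33.0 |
| spring | 4.00 | 0 | 58.6 | 0.6 | 40.5 |
| noon | 0.833 | 0.4 | 89.2 | 0.4 | 10.4 |
| noon | 1.50 | 0 | 81.8 | 0 | 17.5 |
| noon | 2.50 | 0 | 73.3 | 0.2 | 26.4 |
| noon | 3.00 | 0 | 68.9 | 1.2 | 29.8 |
| noon | 4.00 | 0 | 62.4 | 1.5 | 36.2 |
| autumn | 0.333 | 0.1 | 90.9 | 0.3 | 8.5 |
| autumn | 1.00 | 0.4 | 76.0 | 0 | 23.6 |
| autumn | 2.00 | 0 | 57.8 | 0.9 | 39.6 |
| autumn | 3.00 | 0.1 | 45.4 | 1.7 | 50.4 |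
| autumn | 4.00 | 0 | 35.9 | 4.0 | 59.5 |

(readings scatter by 0.5 percentage points)

- the analysis behind the earlier runs scatters by 0.5 percentage points, standard deviation
- a reading or a percentage of bis adduct counts all its forms, free or not
- a reading of starting material is of its free form alone

* which of these there is most of at the end, counted by the starting material in it, eta (single product / over-reaction product / starting material / bis adduct)
* which of these there is most of at the end, counted by the starting material in it, zeta (single product / over-reaction product / starting material / bis adduct)
* which of these there is most of at the end, counted by the starting material in it, theta (single product / over-reaction product / starting material / bis adduct)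
* the largest of these amounts at the end, in percent of the starting material charged, eta
* the largest of these amounts at the end, in percent of the starting material charged, zeta
* the largest of these amounts at the end, in percent of the starting material charged, theta

Let a be the fraction of the charged starting material still free. Starting material and single product each react with coupling partner, so partner and time cancel from the ratio of the two rates, and single product becomes a function of a: a raised to s, less a, over one less s. Here s is the selectivity factor, the rate constant of the second addition over that of the first. While bis adduct is small, it is about s times the sum of ln(1/a), a and minus one, so the last autumn reading gives s as 0.104, a value read from one bis adduct reading, and such readings scatter by 0.5 percentage points. The rule peaks at a = 8.00%, with single product at 76.9%; that is the end state to aim at.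

The speed comes from the same autumn reading. If partner is spent once per starting material, the logarithm of partner fraction over a grows evenly with time, which gives a constant of 0.00214 M⁻¹ s⁻¹, or 0.0500 min⁻¹ for the recipe. So a is 54.0% at 5.0 min, 23.0% at 15 min and 2.90% at 50 min. The rule turns these into 44.4%, 70.1% and 73.9% of single product.

The weak link is a at 50 min, since bis adduct spends partner a second time. Reforged, partner is reckoned at 31.9% of its charge on average between 15 min and 50 min, which carries the reckoned a from 23.0% down to 4.30%, and the reckoned single product in zeta to 75.6%. Eta should therefore still be led by starting material, and theta and zeta by single product.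

The forecast names starting material at 55.5% for eta, single product at 68% for theta and single product at 74% for zeta, below the figure reckoned here, and adds: “The 50-minute value is the least certain”. The flasks give starting material at 54.1% in eta, single product at 68.9% in theta and single product at 75.9% in zeta.

    starting material + coupling partner → single product (k = 0.00208 M⁻¹ s⁻¹)
    coupling partner + single product → bis adduct (k = 1.87 × 10⁻⁴ M⁻¹ s⁻¹)
    bis adduct → over-reaction product (k = 1.03 × 10⁻⁴ s⁻¹)
    starting material + bis adduct ⇌ idle adduct, settled at all times (K = 5.50 M⁻¹)

With the difference in time taken away, zeta holds 43.7% single product instead of 75.9%, so that difference is the main reason for its amount. With s, zeta's free starting material of 4.39% returns 75.7% of single product; zeta's idle adduct, 4.89% of the charge counted by the starting material it holds, is less than the 60 points lead of single product over bis adduct. For a neighbour of eta with 2.0 M of coupling partner, the reckoning gives a = 34.0% and, through s, 61.8% single product. That neighbour computes to 33.6% of starting material and 60.9% of single product, led by single product.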